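1. The target is what you want, but its isomer grows behind it in elm and alder. I assume one enzyme makes the target and then turns it into the isomer, so that both rates carry the same enzyme activity. That activity then cancels in their ratio, along with time. While [starting material] stays close to its charge, each bit of new product T (target plus isomer) comes out as isomer in the proportion [target]/c, where c is a constant to be read from the runs.

the same everywhere: enzyme 0.01 mol%

| charge | starting material | second substrate | remark | time |
|---|---|---|---|---|
| elm | 0.13 M | 1 equiv | run made earlier |  |
| alder | 0.13 M | 1.5 equiv | run made earlier |  |
| teal | 0.13 M | 1.00 equiv (fed, over 15 min) | all else is in the flask from the start; the feed brings no volume worth counting | 40 min |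
| red | 0.13 M (fed, over 15 min) | 1.00 equiv | all else is in the flask from the start; the feed brings no volume worth counting | 40 min |
| blue | 0.13 M | 1.00 equiv | everything together at the start | 40 min |
| amber | 0.13 M (fed, over 4.0 min) | 1.00 equiv | all else is in the flask from the start; the feed brings no volume worth counting | 40 min |

| run | time / min | target / % | isomer of the product / % |
|---|---|---|---|
| elm | 1.33 | 4.7 | 0.6 |
| elm | 4.00 | 10.3 | 2.6 |
| elm | 6.00 | 11.9 | 3.3 |
| elm | 10.0 | 14.4 | 5.7 |
| elm | 15.0 | 17.0 | 7.8 |
| elm | 20.0 | 17.3 | 9.4 |
| elm | 25.0 | 18.0 | 10.9 |
| alder | 1.00 | 2.6 | 0 |
| alder | 1.33 | 4.0 | 0 |
| alder | 2.00 | 5.4 | 0.1 |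
| alder | 3.00 | 7.7 | 0.6 |
| alder | 5.00 | 9.2 | 2.2 |
| alder | 8.00 | 10.6 | 3.4 |
| alder | 12.0 | 12.0 | 3.5 |

(scatter of a reading: 0.5 percentage points)



- the flask with the highest share of target in target plus isomer of the product ("all alike" if they lie within 1.5 percentage points) (teal / red / blue / amber / all alike)
- share of target in target plus isomer of the product at the end, teal
- share of target in target plus isomer of the product at the end, red
- share of target in target plus isomer of the product at the end, blue
- share of target in target plus isomer of the product at the end, amber

2. There are two independent ways to read c, each from the third reading to the last: c is the mean target times the gain in T, divided by the gain in isomer. Elm gives 26.9%. Alder, with 1.5 equiv of second substrate, gives 25.6%. They differ by 1.3 percentage points, with a scatter of 0.5 points on each reading, so I trust their mean, 26.3%. Call it the balance level, the target level at which the enzyme makes and unmakes target equally fast; it is a selectivity factor in percent of charge. Integrated with c held constant, target = c(one minus exp(−T/c)), so I reckon the share from T and c.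

3. Blue is elm's recipe, and elm's last total, at 25.0 min, is 28.9%, which I take as blue's end total. That gives a blue share of 60.6%.

4. Elm's rate of making T fades at about 0.118 /min. I assume the same fading in a flask fed with starting material, where [starting material] climbs steadily. T is then scaled by (one minus exp(−x))/x, with x the fading constant times the feed time. Red gets 13.6% and a share of 78.1%. Amber gets 23.1% and a share of 66.6%. Both reckonings hold c at the value read at full charge, although [starting material] lies below its charge during the feed, so these two shares are rough. My highest is red.

5. Alder's total at 12.0 min was 15.5%, less than elm's 20.1% at 10.0 min. I read that as extra second substrate costing total in those two runs, so I expect teal, fed with second substrate, to make more than blue and to end below blue's share.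

6. The forecast, for blue and amber and red  lower than my figures, names red, with teal 42%, red 76%, blue 59% and amber 65%, saying “Feeding starting material spends enzyme while target forms slowly, giving the best share.”

7. The flasks give red as highest, with teal 44.7%, red 75.3%, blue 61.7% and amber 67.1%.

    target + enzyme ⇌ isomer of the product + enzyme, rate k1*[enzyme]*[target] forward; the back reaction follows from the equilibrium constant (K = 2.40, k = 370 /M/s)
    second substrate + enzyme ⇌ complex B (K = 5.40 /M, k = 19000 /M/s)
    complex A → enzyme + target (k = 38.0 /s)
    starting material + enzyme ⇌ complex A (K = 2.90 /M, k = 1.10 × 10⁵ /M/s)
    complex B → enzyme + second product (k = 72.0 /s)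
    complex B → spent catalyst (k = 0.0100 /s)

Red's actual end total is 14.8%; with the balance level 26.3%, it gives a share of 76.5%, against 75.3% in the flask. The neighbour flask is red with 0.04 mol% of enzyme. Its end total is 99.9%, and the same reckoning gives 25.7%, against 29.4% in that flask. At 40.0 min the neighbour flask holds 0.130% of its starting material and 70.5% as isomer of the product.

The earlier runs and the new flask are simulated from invented constants; scatter was added.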